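A direct plan would add the aryllithium from the geranylated phloroglucinol bromide A1 to the (3R)-β-hydroxy Weinreb amide A2, close the pyranone of the derived hydroxy ketone A3 by intramolecular Mitsunobu inversion, and oxidise C3 of the (2S)-flavanone A4 last with a flavanone 3-hydroxylase. Its weakest steps would be:
- the enzymatic C3 hydroxylation, because the enzyme might not accept a 6-geranyl-4'-methoxy substrate;
- the Mitsunobu closure, because the carbinol is p-alkoxybenzylic and β to a ketone, so ionisation and elimination to the chalcone would cost ee and material;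
- the aryllithium acylation, because a doubly ortho-substituted aryllithium would meet an amide that carries a lithium alkoxide.

The new plan reads ring C as one carboxylate inserted into an aryne. In the target, C4a carries the acyl carbon C4 and sits between the oxygen-bearing carbons C5 and C8a; a C4a≡C8a aryne polarised by O5 accepts a carboxylate oxygen at C8a and the acyl group at C4a. With an enantiopure trans-3-arylglycidate as the carboxylate, the liberated phenoxide oxygen (the future O1) opens the oxirane at benzylic C2 with inversion. One operation thus joins the fragments, closes the pyranone and delivers the trans C2/C3 pair with O3 already present, so no late C3 oxidation, no Mitsunobu inversion and no aryllithium–amide coupling is needed.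

Key step: step 10

Assumption: the side chain is the (2E)-geranyl group as drawn, and the L-fructose-derived (ent-Shi) diacetate ketone is accessible from L-sorbose by the standard carbohydrate sequence.

Step 1
Reactants: 1 resorcinol; 2 chloromethyl methyl ether (MOMCl)
Product: 3 1,3-bis(methoxymethoxy)benzene
Conditions: MOMCl (2.5 equiv), i-Pr2NEt (3 equiv), CH2Cl2, 0 °C → rt
Reagents that add atoms: 2 chloromethyl methyl ether, COCCl
Why: Williamson-type O-alkylation of both phenols gives the bis-MOM acetal, whose two oxygens later act as cooperative ortho-directing groups for C2.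

Step 2
Reactants: 3 1,3-bis(methoxymethoxy)benzene; 4 (E)-geranyl bromide
Product: 6 2-[(2E)-3,7-dimethylocta-2,6-dien-1-yl]-1,3-bis(methoxymethoxy)benzene, via 2-lithio-1,3-bis(methoxymethoxy)benzene 5 (not isolated)
Conditions: n-BuLi (1.1 equiv), THF, 0 °C → rt, 1 h; CuI (10 mol%), 4 (1.1 equiv), −78 °C → rt
Reagents that add atoms: 4 (E)-geranyl bromide, CC(C)=CCC/C(C)=C/CBr
Why: Directed ortho-metalation should occur at the one carbon flanked by both OMOM groups, and copper-catalysed SN2 allylation keeps the (E)-alkene, so the geranyl group sits between the oxygens that become O5 and O7.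

Step 3
Reactants: 6 2-geranyl-1,3-bis(methoxymethoxy)benzene; 7 bis(pinacolato)diboron; 8 hydrogen peroxide
Product: 10 4-[(2E)-3,7-dimethylocta-2,6-dien-1-yl]-3,5-bis(methoxymethoxy)phenol, via aryl pinacol boronate 9 (not isolated)
Conditions: [Ir(OMe)(cod)]2 (1.5 mol%), 4,4'-di-tert-butyl-2,2'-bipyridine (3 mol%), 7 (0.7 equiv), THF, 50 °C; then aq. NaOH, 30% H2O2, 0 °C
Reagents that add atoms: 8 hydrogen peroxide, OO
Why: Sterically governed iridium-catalysed C–H borylation should select C5, the only ring C–H without an ortho substituent, and boronate oxidation turns it into the third ring oxygen, so the phloroglucinol pattern is desymmetrised without statistical protection.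

Step 4
Reactants: 10 4-geranyl-3,5-bis(methoxymethoxy)phenol; 11 N-bromosuccinimide
Product: 12 2-bromo-4-[(2E)-3,7-dimethylocta-2,6-dien-1-yl]-3,5-bis(methoxymethoxy)phenol
Conditions: NBS (1.0 equiv), CH2Cl2, −78 °C, dark
Reagents that add atoms: 11 N-bromosuccinimide, O=C1CCC(=O)N1Br
Why: Electrophilic aromatic bromination of the trioxygenated ring (para position blocked by geranyl, the two ortho positions equivalent) should be far faster than attack on the trisubstituted alkenes at −78 °C.

Step 5
Reactants: 12 2-bromo-4-geranyl-3,5-bis(methoxymethoxy)phenol; 13 hexamethyldisilazane; 14 trifluoromethanesulfonic anhydride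
Product: 17 4-[(2E)-3,7-dimethylocta-2,6-dien-1-yl]-3,5-bis(methoxymethoxy)-2-(trimethylsilyl)phenyl trifluoromethanesulfonate, via aryl trimethylsilyl ether 15 (not isolated), via lithium 2-silylphenoxide 16 (not isolated)
Conditions: HMDS (1.5 equiv), THF, 65 °C, then evaporation; n-BuLi (1.1 equiv), THF, −100 °C; Tf2O (1.2 equiv), −100 → −78 °C
Reagents that add atoms: 13 hexamethyldisilazane, C[Si](C)(C)N[Si](C)(C)C; 14 trifluoromethanesulfonic anhydride, O=S(=O)(OS(=O)(=O)C(F)(F)F)C(F)(F)F
Why: O-silylation, bromine–lithium exchange and retro-Brook 1,3-O→C silyl migration give the ortho-silyl phenoxide, which is triflated to the ortho-silylaryl triflate aryne precursor.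

Step 6
Reactants: 18 isovanillin (3-hydroxy-4-methoxybenzaldehyde); 2 chloromethyl methyl ether
Product: 19 4-methoxy-3-(methoxymethoxy)benzaldehyde
Conditions: MOMCl (1.3 equiv), i-Pr2NEt (1.6 equiv), CH2Cl2, 0 °C → rt
Reagents that add atoms: 2 chloromethyl methyl ether, COCCl
Why: O-alkylation masks the B-ring phenol, which would otherwise add to the aryne in the key step, as an acetal that survives base, fluoride and oxidant.

Step 7
Reactants: 19 4-methoxy-3-(methoxymethoxy)benzaldehyde; 20 methyl (triphenylphosphoranylidene)acetate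
Product: 21 methyl (2E)-3-[4-methoxy-3-(methoxymethoxy)phenyl]prop-2-enoate
Conditions: 20 (1.2 equiv), toluene, 80 °C
Reagents that add atoms: 20 methyl (triphenylphosphoranylidene)acetate, COC(=O)C=P(c1ccccc1)(c1ccccc1)c1ccccc1
Why: Wittig olefination with a stabilised ylide should give the (E)-cinnamate, whose geometry later fixes the trans relationship of the epoxide.

Step 8
Reactants: 21 methyl (2E)-3-[4-methoxy-3-(methoxymethoxy)phenyl]prop-2-enoate; 22 Oxone (potassium peroxymonosulfate)
Product: 23 methyl (2R,3S)-3-[4-methoxy-3-(methoxymethoxy)phenyl]oxirane-2-carboxylate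
Conditions: ent-Shi diacetate ketone (25 mol%), Oxone, NaHCO3, Bu4NHSO4 (cat.), MeCN/aq. Na2EDTA, 0 °C; recrystallisation
Reagents that add atoms: 22 Oxone (potassium peroxymonosulfate), [K+].[O-]S(=O)(=O)OO
Why: In this Shi epoxidation the chiral dioxirane transfers oxygen to the (E)-alkene by stereospecific syn addition through a spiro transition state, and because the D-fructose-derived ketone gives (2S,3R)-glycidates from (E)-cinnamates, the L-series ketone should set both stereocentres as (2R,3S) in the trans-epoxide.

Step 9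
Reactants: 23 methyl (2R,3S)-glycidate; 24 potassium trimethylsilanolate
Product: 25 potassium (2R,3S)-3-[4-methoxy-3-(methoxymethoxy)phenyl]oxirane-2-carboxylate
Conditions: KOSiMe3 (1.0 equiv), THF, 0 °C → rt; filtration, drying in vacuo
Reagents that add atoms: 24 potassium trimethylsilanolate, C[Si](C)(C)[O-].[K+]
Why: Anhydrous silanolate ester cleavage delivers the dry carboxylate salt directly, so the free glycidic acid (prone to decarboxylation) is never formed and the non-enolisable oxirane centres stay untouched.

Step 10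
Reactants: 17 ortho-silylaryl triflate; 25 potassium (2R,3S)-glycidate
Product: 28 (2R,3R)-6-[(2E)-3,7-dimethylocta-2,6-dien-1-yl]-3-hydroxy-2-[4-methoxy-3-(methoxymethoxy)phenyl]-5,7-bis(methoxymethoxy)chroman-4-one, via aryne 26 (not isolated), via epoxy ketone phenoxide 27 (not isolated)
Conditions: 25 (1.5 equiv), KF (3 equiv), 18-crown-6 (3 equiv), THF, 0 °C; 17 (1.0 equiv) added over 2 h, then rt; then AcOH (5 equiv), rt → 40 °C
Reagents that add atoms: none
Why: Fluoride-induced 1,2-elimination of 17 gives aryne 26; the carboxylate oxygen of 25 adds at the aryne carbon distal to the OMOM-bearing carbon (the future C8a), and the resulting aryl anion (future C4a, flanked by the new ester oxygen and OMOM) undergoes a 1,3-O→C acyl shift of the anionic Fries type through a four-membered alkoxide to give phenoxide 27, with no acid present to protonate the anion first and no readily removable oxirane α-hydrogen. The closest known reaction type is the insertion of arynes into the acyl C–O bond of carboxylic acids to give ortho-hydroxyaryl ketones, which with unsaturated acids continues in the same flask to chromanones and flavones. The pyranone ring then closes by 6-endo-tet opening of the oxirane, the ortho oxygen attacking the benzylic carbon anti to the epoxide C–O bond, either as the phenoxide or, after the acetic acid quench, as the hydrogen-bonded phenol under acid assistance. C3 of the product is the untouched (R)-oxirane carbon and C2 arises from the (S)-benzylic carbon with inversion, which gives the (2R,3R)-trans pair; even a loose, cation-like transition state should close trans to the fixed C3 oxygen. The step needs three selectivities: aryne regiochemistry (secured by the OMOM group next to the aryne and the H on the other side), acyl shift before protonation (secured by the dry potassium salt in THF), and 6-endo over 5-exo opening (secured by the 4-methoxyaryl group, which stabilises positive charge at the benzylic carbon, and by finishing the closure under acid).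

Step 11
Reactants: 28 tri-O-MOM dihydroflavonol
Product: 29 4'-O-methyldiplacol, (2R,3R)-6-[(2E)-3,7-dimethylocta-2,6-dien-1-yl]-3,5,7-trihydroxy-2-(3-hydroxy-4-methoxyphenyl)chroman-4-one
Conditions: 3 M aq. HCl/MeOH (1:6), 45 °C
Reagents that add atoms: none
Why: Acid-catalysed acetal exchange with methanol should remove the three aryl MOM groups (the chelated 5-O-MOM first) under conditions too mild to cyclise the geranyl chain or to disturb the thermodynamically preferred trans-dihydroflavonol.

Compound list
1 | resorcinol | Oc1cccc(O)c1 | starting material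
2 | chloromethyl methyl ether | COCCl | starting material
3 | 1,3-bis(methoxymethoxy)benzene | COCOc1cccc(OCOC)c1 | intermediate
4 | (E)-geranyl bromide | CC(C)=CCC/C(C)=C/CBr | starting material
5 | 2-lithio-1,3-bis(methoxymethoxy)benzene | [Li]c1c(OCOC)cccc1OCOC | intermediate
6 | 2-[(2E)-3,7-dimethylocta-2,6-dien-1-yl]-1,3-bis(methoxymethoxy)benzene | COCOc1cccc(OCOC)c1C/C=C(\C)CCC=C(C)C | intermediate
7 | bis(pinacolato)diboron | CC1(C)OB(OC1(C)C)B1OC(C)(C)C(C)(C)O1 | starting material
8 | hydrogen peroxide | OO | starting material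
9 | 2-[4-geranyl-3,5-bis(methoxymethoxy)phenyl]-4,4,5,5-tetramethyl-1,3,2-dioxaborolane | CC1(C)OB(OC1(C)C)c1cc(OCOC)c(C/C=C(\C)CCC=C(C)C)c(OCOC)c1 | intermediate
10 | 4-[(2E)-3,7-dimethylocta-2,6-dien-1-yl]-3,5-bis(methoxymethoxy)phenol | Oc1cc(OCOC)c(C/C=C(\C)CCC=C(C)C)c(OCOC)c1 | intermediate
11 | N-bromosuccinimide | O=C1CCC(=O)N1Br | starting material
12 | 2-bromo-4-[(2E)-3,7-dimethylocta-2,6-dien-1-yl]-3,5-bis(methoxymethoxy)phenol | Oc1cc(OCOC)c(C/C=C(\C)CCC=C(C)C)c(OCOC)c1Br | intermediate
13 | hexamethyldisilazane | C[Si](C)(C)N[Si](C)(C)C | starting material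
14 | trifluoromethanesulfonic anhydride | O=S(=O)(OS(=O)(=O)C(F)(F)F)C(F)(F)F | starting material
15 | [2-bromo-4-geranyl-3,5-bis(methoxymethoxy)phenoxy]trimethylsilane | C[Si](C)(C)Oc1cc(OCOC)c(C/C=C(\C)CCC=C(C)C)c(OCOC)c1Br | intermediate
16 | lithium 4-geranyl-3,5-bis(methoxymethoxy)-2-(trimethylsilyl)phenoxide | [Li+].[O-]c1cc(OCOC)c(C/C=C(\C)CCC=C(C)C)c(OCOC)c1[Si](C)(C)C | intermediate
17 | 4-[(2E)-3,7-dimethylocta-2,6-dien-1-yl]-3,5-bis(methoxymethoxy)-2-(trimethylsilyl)phenyl trifluoromethanesulfonate | C[Si](C)(C)c1c(OS(=O)(=O)C(F)(F)F)cc(OCOC)c(C/C=C(\C)CCC=C(C)C)c1OCOC | intermediate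
18 | isovanillin (3-hydroxy-4-methoxybenzaldehyde) | COc1ccc(C=O)cc1O | starting material
19 | 4-methoxy-3-(methoxymethoxy)benzaldehyde | COCOc1cc(C=O)ccc1OC | intermediate
20 | methyl (triphenylphosphoranylidene)acetate | COC(=O)C=P(c1ccccc1)(c1ccccc1)c1ccccc1 | starting material
21 | methyl (2E)-3-[4-methoxy-3-(methoxymethoxy)phenyl]prop-2-enoate | COCOc1cc(/C=C/C(=O)OC)ccc1OC | intermediate
22 | Oxone (potassium peroxymonosulfate) | [K+].[O-]S(=O)(=O)OO | starting material
23 | methyl (2R,3S)-3-[4-methoxy-3-(methoxymethoxy)phenyl]oxirane-2-carboxylate | COC(=O)[C@@H]1O[C@H]1c1ccc(OC)c(OCOC)c1 | intermediate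
24 | potassium trimethylsilanolate | C[Si](C)(C)[O-].[K+] | starting material
25 | potassium (2R,3S)-3-[4-methoxy-3-(methoxymethoxy)phenyl]oxirane-2-carboxylate | [K+].[O-]C(=O)[C@@H]1O[C@H]1c1ccc(OC)c(OCOC)c1 | intermediate
26 | 4-geranyl-3,5-bis(methoxymethoxy)benzyne (aryne between the former C–OTf and C–SiMe3 carbons) | COCOC1=CC#CC(OCOC)=C1C/C=C(\C)CCC=C(C)C | intermediate
27 | potassium 4-geranyl-3,5-bis(methoxymethoxy)-2-{[(2R,3S)-3-(4-methoxy-3-(methoxymethoxy)phenyl)oxiran-2-yl]carbonyl}phenoxide | [K+].[O-]c1cc(OCOC)c(C/C=C(\C)CCC=C(C)C)c(OCOC)c1C(=O)[C@@H]1O[C@H]1c1ccc(OC)c(OCOC)c1 | intermediate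
28 | (2R,3R)-6-[(2E)-3,7-dimethylocta-2,6-dien-1-yl]-3-hydroxy-2-[4-methoxy-3-(methoxymethoxy)phenyl]-5,7-bis(methoxymethoxy)chroman-4-one | COCOc1cc([C@H]2Oc3cc(OCOC)c(C/C=C(\C)CCC=C(C)C)c(OCOC)c3C(=O)[C@@H]2O)ccc1OC | intermediate
29 | 4'-O-methyldiplacol, (2R,3R) | COc1ccc([C@H]2Oc3cc(O)c(C/C=C(\C)CCC=C(C)C)c(O)c3C(=O)[C@@H]2O)cc1O | target

Total steps: 11. Longest linear sequence: 7 (steps 1–5, 10 and 11).

Steps most likely to fail

1. Step 10. The aryl anion could be protonated before the acyl shift, leaving an aryl ester. The phenoxide could open the oxirane at the α-carbon (5-exo) instead of the benzylic carbon. The product alkoxide could also be arylated by further aryne or epimerised by base. Fallback, from 12 and 25 back to 28, without an aryne: Steglich-type coupling of 25 with bromophenol 12 (EDC·HCl, DMAP, CH2Cl2, 0 °C) would give the aryl glycidate F1. Bromine–lithium exchange (n-BuLi, THF, −100 °C) would trigger the anionic ortho-Fries acyl shift, and a cold AcOH quench would give the 2'-hydroxy epoxy ketone F2. Catalytic camphorsulfonic acid (CH2Cl2, 0 °C) would then close the ring at the benzylic carbon to 28.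

2. Step 3. Iridium hydrides and the hydrogen formed during borylation could isomerise, hydroborate or reduce the geranyl alkenes, or the alkenes could slow the catalyst. Fallback, from 3 back to 10, with the oxygen installed before the side chain: 3 would be borylated at C5 under the same conditions to the aryl boronate F3 and oxidised to 3,5-bis(methoxymethoxy)phenol F4. TIPSCl/imidazole would give the silyl ether F5. Lithiation between the two OMOM groups (n-BuLi, THF, 0 °C) to the aryllithium F6 and copper-catalysed reaction with 4 would give the geranylated silyl ether F7, and TBAF would release 10.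

3. Step 8. Oxygen transfer from the chiral dioxirane to the conjugated ester could be slow relative to decomposition of the ketone, or facial selectivity could be incomplete. Fallback, from 19 back to 23, by resolution instead of asymmetric catalysis: Darzens condensation of 19 with methyl chloroacetate (NaOMe, MeOH, −10 °C) would give the racemic trans-glycidate F8. Lipase-catalysed enantioselective hydrolysis (toluene/pH 8 buffer), as established for the 4-methoxyphenyl analogue, would consume the (2S,3R)-ester, whose acid decarboxylates to the arylacetaldehyde, and leave 23.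

Further compounds
F1 | step 10 | 2-bromo-4-[(2E)-3,7-dimethylocta-2,6-dien-1-yl]-3,5-bis(methoxymethoxy)phenyl (2R,3S)-3-[4-methoxy-3-(methoxymethoxy)phenyl]oxirane-2-carboxylate | COCOc1cc(OC(=O)[C@@H]2O[C@H]2c2ccc(OC)c(OCOC)c2)c(Br)c(OCOC)c1C/C=C(\C)CCC=C(C)C
F2 | step 10 | {3-[(2E)-3,7-dimethylocta-2,6-dien-1-yl]-6-hydroxy-2,4-bis(methoxymethoxy)phenyl}[(2R,3S)-3-(4-methoxy-3-(methoxymethoxy)phenyl)oxiran-2-yl]methanone | Oc1cc(OCOC)c(C/C=C(\C)CCC=C(C)C)c(OCOC)c1C(=O)[C@@H]1O[C@H]1c1ccc(OC)c(OCOC)c1
F3 | step 3 | 2-[3,5-bis(methoxymethoxy)phenyl]-4,4,5,5-tetramethyl-1,3,2-dioxaborolane | COCOc1cc(OCOC)cc(B2OC(C)(C)C(C)(C)O2)c1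
F4 | step 3 | 3,5-bis(methoxymethoxy)phenol | COCOc1cc(O)cc(OCOC)c1
F5 | step 3 | [3,5-bis(methoxymethoxy)phenoxy]tri(propan-2-yl)silane | COCOc1cc(O[Si](C(C)C)(C(C)C)C(C)C)cc(OCOC)c1
F6 | step 3 | [4-lithio-3,5-bis(methoxymethoxy)phenoxy]tri(propan-2-yl)silane | COCOc1cc(O[Si](C(C)C)(C(C)C)C(C)C)cc(OCOC)c1[Li]
F7 | step 3 | {4-[(2E)-3,7-dimethylocta-2,6-dien-1-yl]-3,5-bis(methoxymethoxy)phenoxy}tri(propan-2-yl)silane | COCOc1cc(O[Si](C(C)C)(C(C)C)C(C)C)cc(OCOC)c1C/C=C(\C)CCC=C(C)C
F8 | step 8 | racemic trans-methyl 3-[4-methoxy-3-(methoxymethoxy)phenyl]oxirane-2-carboxylate | COC(=O)C1OC1c1ccc(OC)c(OCOC)c1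
A1 | direct plan | {[2-bromo-4-((2E)-3,7-dimethylocta-2,6-dien-1-yl)-3,5-bis(methoxymethoxy)phenyl]oxy}(tert-butyl)dimethylsilane | COCOc1c(Br)c(O[Si](C)(C)C(C)(C)C)cc(OCOC)c1C/C=C(\C)CCC=C(C)C
A2 | direct plan | (3R)-3-hydroxy-N-methoxy-3-[4-methoxy-3-(methoxymethoxy)phenyl]-N-methylpropanamide | CON(C)C(=O)C[C@@H](O)c1ccc(OC)c(OCOC)c1
A3 | direct plan | (3R)-1-{3-geranyl-6-hydroxy-2,4-bis(methoxymethoxy)phenyl}-3-hydroxy-3-[4-methoxy-3-(methoxymethoxy)phenyl]propan-1-one | COc1ccc([C@H](O)CC(=O)c2c(OCOC)c(C/C=C(\C)CCC=C(C)C)c(OCOC)cc2O)cc1OCOC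
A4 | direct plan | (2S)-6-geranyl-5,7-dihydroxy-2-(3-hydroxy-4-methoxyphenyl)chroman-4-one | COc1ccc([C@H]2Oc3cc(O)c(C/C=C(\C)CCC=C(C)C)c(O)c3C(=O)C2)cc1O
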